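**Retrosynthetic overview**

1. The strategy rests on the fully substituted benzene ring of the (R)-2-isopropenyl-2,3-dihydrobenzofuran (C3a, C4, C5, C6, C7, C7a): oxygen on C4, C6 and C7a alternates with carbon on C3a, C5 and C7, and C7 carries the CH2 bridge to C3 of the 4-hydroxy-2-pyranone ring. A 3-alkoxycyclobutenone plus a siloxyalkyne deliver exactly this pattern.
2. Last bond: bridge CH2–C3 of the pyranone, by quinone-methide alkylation of 6-ethyl-4-hydroxy-5-methyl-2-pyranone (from pentan-3-one and malonyl dichloride). Before it: the C5 isobutyryl group via C5–Br/C5–Li, and chelation-assisted O4-demethylation.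
3. Dihydrofuran ring: O1–C2 by asymmetric palladium-catalysed allylic etherification of the single free phenol (on C7a) onto an (E)-allylic methyl carbonate, setting C2 as R.
4. Benzene ring: benzannulation of a cyclobutenone (supplies C7a, C3a, C4, C5) with a siloxyalkyne (supplies C6, C7), forming C7–C7a, C5–C6 and C3a–C7a.
5. Ring order: benzene ring (step 9), dihydrofuran ring (step 10); the pyranone ring is built separately (step 16) and joined in step 17.

Key step: step 9

Remark 1: O4 is carried as a methyl ether (from methoxyethyne), because its late cleavage is an SN2 displacement by iodide inside a magnesium chelate; a higher alkyl ether would need boron halides, which are expected to open the allylic aryl ether of the dihydrofuran ring.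
Remark 2: the (R,R) ligand in step 10 is assigned by analogy with closely related closures to 2-isopropenyl-2,3-dihydrobenzofurans; the (S,S) ligand would give the mirror-image ether.

**Route**

Step 1
Reactants: 1 2-methyl-2-vinyloxirane (racemic); 2 di-tert-butyl malonate
Product: 3 di-tert-butyl 2-[(2E)-4-hydroxy-3-methylbut-2-en-1-yl]propanedioate
Conditions: Pd(PPh3)4 (3 mol%), THF, 0 °C → rt
Reagents that add atoms: none
Why: Tsuji–Trost allylic alkylation under neutral conditions: zerovalent palladium opens the vinyl epoxide to a π-allyl complex whose alkoxide deprotonates the malonate, and the soft carbanion attacks the unsubstituted allyl terminus (1,4-addition), the syn placement of the CH2O group in the complex favouring the E-alkene; any Z-isomer is removed here by chromatography.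

Step 2
Reactants: 3 di-tert-butyl 2-[(2E)-4-hydroxy-3-methylbut-2-en-1-yl]propanedioate
Product: 4 di-tert-butyl 2-[(2E)-4-(methoxycarbonyloxy)-3-methylbut-2-en-1-yl]propanedioate
Conditions: ClCO2Me, pyridine, CH2Cl2, 0 °C
Reagents that add atoms: methyl chloroformate, COC(=O)Cl
Why: Acylation of the primary allylic alcohol with a chloroformate under pyridine gives the mixed carbonate that later serves as the leaving group for palladium; the hindered, weakly acidic malonate C–H is not acylated under these conditions.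

Step 3
Reactants: 4 di-tert-butyl 2-[(2E)-4-(methoxycarbonyloxy)-3-methylbut-2-en-1-yl]propanedioate
Product: 6 (4E)-6-(methoxycarbonyloxy)-5-methylhex-4-enoic acid, via diacid 5 (not isolated)
Conditions: CF3CO2H, CH2Cl2, 0 °C → rt; evaporate; toluene, 110 °C
Reagents that add atoms: none
Why: Acidolysis of the two tert-butyl esters (E1 loss of 2-methylpropene) gives the malonic acid, which loses carbon dioxide on heating through the cyclic six-membered transition state of malonic acid decarboxylation; the methyl carbonate and the E-alkene, deactivated by the allylic oxygen, should tolerate the brief acid exposure.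

Step 4
Reactants: 6 (4E)-6-(methoxycarbonyloxy)-5-methylhex-4-enoic acid
Product: 7 (4E)-6-(methoxycarbonyloxy)-5-methylhex-4-enoyl chloride
Conditions: (COCl)2, DMF (cat.), CH2Cl2, 0 °C → rt; evaporate
Reagents that add atoms: oxalyl chloride, O=C(Cl)C(=O)Cl
Why: Vilsmeier-type activation by oxalyl chloride and catalytic DMF converts the acid into the acyl chloride under conditions that leave the carbonate and the alkene untouched.

Step 5
Reactants: 8 2-chloro-1,1-dimethoxyethane
Product: 11 methoxyethyne, via chlorovinyl ether 9 (not isolated), via sodium acetylide 10 (not isolated)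
Conditions: NaNH2 (3 equiv), liquid NH3, −33 °C; then aq. NaCl, −70 °C; distilled into cold Et2O
Reagents that add atoms: none
Why: Twofold base-induced β-elimination (methanol, then hydrogen chloride) is the classical alkoxyethyne synthesis; the product is held as its sodium acetylide until the cold aqueous quench and is used as a cold solution because of its volatility.

Step 6
Reactants: 7 (4E)-6-(methoxycarbonyloxy)-5-methylhex-4-enoyl chloride; 11 methoxyethyne
Product: 13 (2E)-4-(2-methoxy-4-oxocyclobut-2-en-1-yl)-2-methylbut-2-en-1-yl methyl carbonate (racemic), via ketene 12 (not isolated)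
Conditions: Et3N, Et2O, 0 °C → rt (closed vessel), slow addition of 7 to excess 11
Reagents that add atoms: none
Why: Dehydrochlorination gives the monoalkylketene, which is trapped in situ by a [2+2] ketene–ynol ether cycloaddition; the nucleophilic terminal carbon of the ynol ether bonds to the ketene carbonyl carbon, so the methoxy group lands on C3 and the side chain on C4 of the cyclobutenone, and slow addition to excess alkyne suppresses ketene dimerisation.

Step 7
Reactants: 14 prop-2-yn-1-ol
Product: 15 tert-butyldimethyl(prop-2-yn-1-yloxy)silane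
Conditions: t-BuMe2SiCl, imidazole, CH2Cl2, rt
Reagents that add atoms: tert-butyldimethylsilyl chloride, CC(C)(C)[Si](C)(C)Cl
Why: Imidazole-promoted silylation of a primary alcohol is routine and gives an ether stable to the strong base of step 8.

Step 8
Reactants: 15 tert-butyldimethyl(prop-2-yn-1-yloxy)silane
Product: 18 tert-butyldimethyl{[3-(triisopropylsilyloxy)prop-2-yn-1-yl]oxy}silane, via lithium acetylide 16 (not isolated), via lithium ynolate 17 (not isolated)
Conditions: LiN(SiMe3)2, THF, −78 °C; t-BuOOLi (from t-BuOOH and LiN(SiMe3)2), −78 → 0 °C; then i-Pr3SiOTf, −78 → 0 °C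
Reagents that add atoms: tert-butyl hydroperoxide, CC(C)(C)OO; triisopropylsilyl trifluoromethanesulfonate, CC(C)[Si](C(C)C)(C(C)C)OS(=O)(=O)C(F)(F)F
Why: Oxidation of the lithium acetylide by lithium tert-butyl peroxide (electrophilic oxygen transfer with loss of lithium tert-butoxide) gives the lithium ynolate, which the bulky, hard silyl triflate captures on oxygen to give the siloxyalkyne (Julia-type ynolate formation with O-silylation).

Step 9
Reactants: 13 (2E)-4-(2-methoxy-4-oxocyclobut-2-en-1-yl)-2-methylbut-2-en-1-yl methyl carbonate; 18 tert-butyldimethyl{[3-(triisopropylsilyloxy)prop-2-yn-1-yl]oxy}silane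
Product: 23 (2E)-4-[3-({[tert-butyl(dimethyl)silyl]oxy}methyl)-2-hydroxy-6-methoxy-4-(triisopropylsilyloxy)phenyl]-2-methylbut-2-en-1-yl methyl carbonate, via vinylketene 19 (not isolated), via vinylcyclobutenone 20 (not isolated), via dienylketene 21 (not isolated), via cyclohexadienone 22 (not isolated)
Conditions: toluene (0.5 M), 90 °C then 110 °C, argon, 18 in slight excess
Reagents that add atoms: none
Why: Heating opens cyclobutenone 13 by a 4π-electrocyclic reaction to the methoxy-substituted vinylketene 19, which the electron-rich siloxyalkyne 18 captures in a polar [2+2] cycloaddition to give the 4-vinylcyclobutenone 20; a second 4π-opening gives the dienylketene 21, whose 6π-electrocyclisation gives the cyclohexadienone 22, and enolisation gives the phenol 23. The closest known reaction type is the Danheiser benzannulation of cyclobutenones with siloxyalkynes, here applied to a 3-alkoxy-4-alkylcyclobutenone. The one new ring, the benzene ring, is closed by the 6π-electrocyclisation (C3a–C7a) after the [2+2] event has made C7–C7a and C5–C6; no stereocentre is formed, and the stereocentre of racemic 13 becomes the sp2 carbon C3a. The step needs regioselectivity in the [2+2] event, which the polarity of the partners secures: the alkyne carbon remote from the silyloxy group is the nucleophilic one and bonds to the ketene carbonyl carbon, so the CH2OSi arm ends up ortho to the new phenol and the three oxygens end up mutually meta. It also needs the dienylketene with the vinyl group turned inward, which is reached because the opening of 20 is reversible while the 6π-closure and aromatisation are not. The new phenol is flanked by two carbon substituents and should resist acylation by the ketene intermediates, and the allylic carbonate and both silyl ethers are inert to neutral thermolysis.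

Step 10
Reactants: 23 (2E)-4-[3-({[tert-butyl(dimethyl)silyl]oxy}methyl)-2-hydroxy-6-methoxy-4-(triisopropylsilyloxy)phenyl]-2-methylbut-2-en-1-yl methyl carbonate
Product: 24 tert-butyl{[(2R)-4-methoxy-2-(prop-1-en-2-yl)-6-(triisopropylsilyloxy)-2,3-dihydro-1-benzofuran-7-yl]methoxy}dimethylsilane
Conditions: Pd2(dba)3·CHCl3 (2.5 mol%), (R,R)-DACH-phenyl Trost ligand {N,N'-[(1R,2R)-cyclohexane-1,2-diyl]bis[2-(diphenylphosphanyl)benzamide], 7.5 mol%}, AcOH (1 equiv), CH2Cl2, rt
Reagents that add atoms: none
Why: Trost asymmetric allylic alkylation with an oxygen nucleophile: zerovalent palladium ionises the allylic carbonate, the two diastereomeric π-allyl complexes interconvert by π–σ–π isomerisation (helped by acetic acid), and the only free phenol (O on C7a) attacks the internal allyl carbon in a 5-exo closure within the chiral pocket of the (R,R)-ligand, which is expected to set C2 as R; the methoxy group on C4 excludes the regioisomeric closure.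

Step 11
Reactants: 24 tert-butyl{[(2R)-4-methoxy-2-(prop-1-en-2-yl)-6-(triisopropylsilyloxy)-2,3-dihydro-1-benzofuran-7-yl]methoxy}dimethylsilane
Product: 25 {[(2R)-5-bromo-4-methoxy-2-(prop-1-en-2-yl)-6-(triisopropylsilyloxy)-2,3-dihydro-1-benzofuran-7-yl]methoxy}(tert-butyl)dimethylsilane
Conditions: N-bromosuccinimide (1.05 equiv), CH2Cl2, −20 → 0 °C, dark
Reagents that add atoms: N-bromosuccinimide, O=C1CCC(=O)N1Br
Why: Electrophilic aromatic bromination at C5, the only unsubstituted ring carbon, activated by two ortho oxygens (on C4 and C6) and one para oxygen (on C7a), should outpace any reaction of N-bromosuccinimide with the 1,1-disubstituted alkene at low temperature.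

Step 12
Reactants: 25 {[(2R)-5-bromo-4-methoxy-2-(prop-1-en-2-yl)-6-(triisopropylsilyloxy)-2,3-dihydro-1-benzofuran-7-yl]methoxy}(tert-butyl)dimethylsilane; 26 2-methylpropanal
Product: 28 1-[(2R)-7-({[tert-butyl(dimethyl)silyl]oxy}methyl)-4-methoxy-2-(prop-1-en-2-yl)-6-(triisopropylsilyloxy)-2,3-dihydro-1-benzofuran-5-yl]-2-methylpropan-1-ol (mixture of epimers at the carbinol carbon), via aryllithium 27 (not isolated)
Conditions: t-BuLi (2.1 equiv), Et2O, −78 °C; then 26, −78 °C; then H2O
Reagents that add atoms: none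
Why: Bromine–lithium exchange at −78 °C is faster than deprotonation at C3 or silyl migration from oxygen to carbon, and the aryllithium adds to the unhindered aldehyde (1,2-addition); the new carbinol stereocentre is not controlled and is removed in step 13.

Step 13
Reactants: 28 1-[(2R)-7-({[tert-butyl(dimethyl)silyl]oxy}methyl)-4-methoxy-2-(prop-1-en-2-yl)-6-(triisopropylsilyloxy)-2,3-dihydro-1-benzofuran-5-yl]-2-methylpropan-1-ol
Product: 29 1-[(2R)-7-({[tert-butyl(dimethyl)silyl]oxy}methyl)-4-methoxy-2-(prop-1-en-2-yl)-6-(triisopropylsilyloxy)-2,3-dihydro-1-benzofuran-5-yl]-2-methylpropan-1-one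
Conditions: Dess–Martin periodinane, pyridine, CH2Cl2, 0 °C → rt
Reagents that add atoms: none
Why: Dess–Martin oxidation of the secondary benzylic alcohol under buffered, non-acidic conditions gives the aryl ketone without ionising the electron-rich benzylic positions.

Step 14
Reactants: 29 1-[(2R)-7-({[tert-butyl(dimethyl)silyl]oxy}methyl)-4-methoxy-2-(prop-1-en-2-yl)-6-(triisopropylsilyloxy)-2,3-dihydro-1-benzofuran-5-yl]-2-methylpropan-1-one
Product: 30 1-[(2R)-7-({[tert-butyl(dimethyl)silyl]oxy}methyl)-4-hydroxy-2-(prop-1-en-2-yl)-6-(triisopropylsilyloxy)-2,3-dihydro-1-benzofuran-5-yl]-2-methylpropan-1-one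
Conditions: MgI2·OEt2 (3 equiv), toluene, 70 °C; then H2O
Reagents that add atoms: none
Why: Chelation-assisted O-demethylation: magnesium bound between the ketone oxygen and the C4 methoxy oxygen activates the O–CH3 bond for SN2 attack by iodide, and because O6 is still silylated the carbonyl can chelate only toward O4; the allylic aryl ether O1 and the silyl ethers offer no such chelate and should be left intact.

Step 15
Reactants: 31 pentan-3-one
Product: 32 trimethyl(pent-2-en-3-yloxy)silane
Conditions: Me3SiOTf, Et3N, CH2Cl2, 0 °C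
Reagents that add atoms: trimethylsilyl trifluoromethanesulfonate, C[Si](C)(C)OS(=O)(=O)C(F)(F)F
Why: Soft enolisation of the symmetrical ketone with a silyl triflate and a tertiary amine gives the trimethylsilyl enol ether, whose alkene geometry is irrelevant.

Step 16
Reactants: 32 trimethyl(pent-2-en-3-yloxy)silane; 33 malonyl dichloride
Product: 35 6-ethyl-4-hydroxy-5-methyl-2H-pyran-2-one, via acyl chloride 34 (not isolated)
Conditions: Et2O, −78 °C → rt
Reagents that add atoms: none
Why: C-acylation of the silyl enol ether by malonyl dichloride gives a 3,5-dioxoacyl chloride that lactonises through the enol oxygen and tautomerises to the 4-hydroxy-2-pyranone (Effenberger pyranone synthesis).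

Step 17
Reactants: 30 1-[(2R)-7-({[tert-butyl(dimethyl)silyl]oxy}methyl)-4-hydroxy-2-(prop-1-en-2-yl)-6-(triisopropylsilyloxy)-2,3-dihydro-1-benzofuran-5-yl]-2-methylpropan-1-one; 35 6-ethyl-4-hydroxy-5-methyl-2H-pyran-2-one
Product: 38 3-{[(2R)-4,6-dihydroxy-5-(2-methylpropanoyl)-2-(prop-1-en-2-yl)-2,3-dihydro-1-benzofuran-7-yl]methyl}-6-ethyl-4-hydroxy-5-methyl-2H-pyran-2-one (CNP0206652.1), via triol 36 (not isolated), via quinone methide 37 (not isolated)
Conditions: Bu4NF (2.2 equiv), AcOH (2.2 equiv), THF, 0 °C → rt; then 35 (3 equiv), NaOAc, 45 °C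
Reagents that add atoms: none
Why: Fluoride removes both silyl groups, the resulting 2-hydroxybenzyl alcohol, activated by oxygen on C4, C6 and C7a, loses water in the acetate buffer to an ortho-quinone methide, and C3 of the 4-hydroxypyranone adds in a Michael fashion with rearomatisation; the fully substituted benzene ring offers no competing carbon nucleophile.

**Compound list**

1 | 2-methyl-2-vinyloxirane (racemic) | CC1(C=C)CO1 | starting material
2 | di-tert-butyl malonate | CC(C)(C)OC(=O)CC(=O)OC(C)(C)C | starting material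
3 | di-tert-butyl 2-[(2E)-4-hydroxy-3-methylbut-2-en-1-yl]propanedioate | CC(C)(C)OC(=O)C(C/C=C(\C)CO)C(=O)OC(C)(C)C | intermediate
4 | di-tert-butyl 2-[(2E)-4-(methoxycarbonyloxy)-3-methylbut-2-en-1-yl]propanedioate | CC(C)(C)OC(=O)C(C/C=C(\C)COC(=O)OC)C(=O)OC(C)(C)C | intermediate
5 | 2-[(2E)-4-(methoxycarbonyloxy)-3-methylbut-2-en-1-yl]propanedioic acid (not isolated) | OC(=O)C(C/C=C(\C)COC(=O)OC)C(=O)O | intermediate
6 | (4E)-6-(methoxycarbonyloxy)-5-methylhex-4-enoic acid | OC(=O)CC/C=C(\C)COC(=O)OC | intermediate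
7 | (4E)-6-(methoxycarbonyloxy)-5-methylhex-4-enoyl chloride | ClC(=O)CC/C=C(\C)COC(=O)OC | intermediate
8 | 2-chloro-1,1-dimethoxyethane | COC(CCl)OC | starting material
9 | 1-chloro-2-methoxyethene (not isolated) | COC=CCl | intermediate
10 | sodium methoxyethynide (not isolated) | [Na]C#COC | intermediate
11 | methoxyethyne | COC#C | intermediate
12 | (2E)-2-methyl-6-oxohexa-2,5-dien-1-yl methyl carbonate, the ketene (not isolated) | O=C=CC/C=C(\C)COC(=O)OC | intermediate
13 | (2E)-4-(2-methoxy-4-oxocyclobut-2-en-1-yl)-2-methylbut-2-en-1-yl methyl carbonate (racemic) | O=C1C=C(OC)C1C/C=C(\C)COC(=O)OC | intermediate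
14 | prop-2-yn-1-ol | C#CCO | starting material
15 | tert-butyldimethyl(prop-2-yn-1-yloxy)silane | C#CCO[Si](C)(C)C(C)(C)C | intermediate
16 | lithium acetylide of 15 (not isolated) | [Li]C#CCO[Si](C)(C)C(C)(C)C | intermediate
17 | lithium 3-{[tert-butyl(dimethyl)silyl]oxy}prop-1-yn-1-olate (not isolated) | [Li]OC#CCO[Si](C)(C)C(C)(C)C | intermediate
18 | tert-butyldimethyl{[3-(triisopropylsilyloxy)prop-2-yn-1-yl]oxy}silane | CC(C)[Si](C(C)C)(C(C)C)OC#CCO[Si](C)(C)C(C)(C)C | intermediate
19 | (2E)-6-methoxy-2-methyl-8-oxoocta-2,5,7-trien-1-yl methyl carbonate, the vinylketene (not isolated) | O=C=CC(OC)=CC/C=C(\C)COC(=O)OC | intermediate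
20 | 2-({[tert-butyl(dimethyl)silyl]oxy}methyl)-4-[(4E)-1-methoxy-6-(methoxycarbonyloxy)-5-methylhexa-1,4-dien-1-yl]-3-(triisopropylsilyloxy)cyclobut-2-en-1-one (not isolated) | O=C1C(CO[Si](C)(C)C(C)(C)C)=C(O[Si](C(C)C)(C(C)C)C(C)C)C1C(OC)=CC/C=C(\C)COC(=O)OC | intermediate
21 | dienylketene from ring opening of 20 (not isolated) | O=C=C(CO[Si](C)(C)C(C)(C)C)C(O[Si](C(C)C)(C(C)C)C(C)C)=CC(OC)=CC/C=C(\C)COC(=O)OC | intermediate
22 | 2-({[tert-butyl(dimethyl)silyl]oxy}methyl)-5-methoxy-6-[(2E)-4-(methoxycarbonyloxy)-3-methylbut-2-en-1-yl]-3-(triisopropylsilyloxy)cyclohexa-2,4-dien-1-one (not isolated) | O=C1C(CO[Si](C)(C)C(C)(C)C)=C(O[Si](C(C)C)(C(C)C)C(C)C)C=C(OC)C1C/C=C(\C)COC(=O)OC | intermediate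
23 | (2E)-4-[3-({[tert-butyl(dimethyl)silyl]oxy}methyl)-2-hydroxy-6-methoxy-4-(triisopropylsilyloxy)phenyl]-2-methylbut-2-en-1-yl methyl carbonate | COC(=O)OC/C(C)=C/Cc1c(O)c(CO[Si](C)(C)C(C)(C)C)c(O[Si](C(C)C)(C(C)C)C(C)C)cc1OC | intermediate
24 | tert-butyl{[(2R)-4-methoxy-2-(prop-1-en-2-yl)-6-(triisopropylsilyloxy)-2,3-dihydro-1-benzofuran-7-yl]methoxy}dimethylsilane | C=C(C)[C@H]1Cc2c(OC)cc(O[Si](C(C)C)(C(C)C)C(C)C)c(CO[Si](C)(C)C(C)(C)C)c2O1 | intermediate
25 | {[(2R)-5-bromo-4-methoxy-2-(prop-1-en-2-yl)-6-(triisopropylsilyloxy)-2,3-dihydro-1-benzofuran-7-yl]methoxy}(tert-butyl)dimethylsilane | C=C(C)[C@H]1Cc2c(OC)c(Br)c(O[Si](C(C)C)(C(C)C)C(C)C)c(CO[Si](C)(C)C(C)(C)C)c2O1 | intermediate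
26 | 2-methylpropanal | CC(C)C=O | starting material
27 | 5-lithio derivative of 24 (not isolated) | C=C(C)[C@H]1Cc2c(OC)c([Li])c(O[Si](C(C)C)(C(C)C)C(C)C)c(CO[Si](C)(C)C(C)(C)C)c2O1 | intermediate
28 | 1-[(2R)-7-({[tert-butyl(dimethyl)silyl]oxy}methyl)-4-methoxy-2-(prop-1-en-2-yl)-6-(triisopropylsilyloxy)-2,3-dihydro-1-benzofuran-5-yl]-2-methylpropan-1-ol (epimers at the carbinol carbon) | C=C(C)[C@H]1Cc2c(OC)c(C(O)C(C)C)c(O[Si](C(C)C)(C(C)C)C(C)C)c(CO[Si](C)(C)C(C)(C)C)c2O1 | intermediate
29 | 1-[(2R)-7-({[tert-butyl(dimethyl)silyl]oxy}methyl)-4-methoxy-2-(prop-1-en-2-yl)-6-(triisopropylsilyloxy)-2,3-dihydro-1-benzofuran-5-yl]-2-methylpropan-1-one | C=C(C)[C@H]1Cc2c(OC)c(C(=O)C(C)C)c(O[Si](C(C)C)(C(C)C)C(C)C)c(CO[Si](C)(C)C(C)(C)C)c2O1 | intermediate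
30 | 1-[(2R)-7-({[tert-butyl(dimethyl)silyl]oxy}methyl)-4-hydroxy-2-(prop-1-en-2-yl)-6-(triisopropylsilyloxy)-2,3-dihydro-1-benzofuran-5-yl]-2-methylpropan-1-one | C=C(C)[C@H]1Cc2c(O)c(C(=O)C(C)C)c(O[Si](C(C)C)(C(C)C)C(C)C)c(CO[Si](C)(C)C(C)(C)C)c2O1 | intermediate
31 | pentan-3-one | CCC(=O)CC | starting material
32 | trimethyl(pent-2-en-3-yloxy)silane | CC=C(CC)O[Si](C)(C)C | intermediate
33 | malonyl dichloride | O=C(Cl)CC(=O)Cl | starting material
34 | 4-methyl-3,5-dioxoheptanoyl chloride (not isolated) | CCC(=O)C(C)C(=O)CC(=O)Cl | intermediate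
35 | 6-ethyl-4-hydroxy-5-methyl-2H-pyran-2-one | CCc1oc(=O)cc(O)c1C | intermediate
36 | 1-[(2R)-4,6-dihydroxy-7-(hydroxymethyl)-2-(prop-1-en-2-yl)-2,3-dihydro-1-benzofuran-5-yl]-2-methylpropan-1-one (not isolated) | C=C(C)[C@H]1Cc2c(O)c(C(=O)C(C)C)c(O)c(CO)c2O1 | intermediate
37 | (2R)-4-hydroxy-7-methylidene-5-(2-methylpropanoyl)-2-(prop-1-en-2-yl)-3,7-dihydro-1-benzofuran-6(2H)-one, the ortho-quinone methide (not isolated) | C=C(C)[C@H]1CC2=C(O1)C(=C)C(=O)C(C(=O)C(C)C)=C2O | intermediate
38 | 3-{[(2R)-4,6-dihydroxy-5-(2-methylpropanoyl)-2-(prop-1-en-2-yl)-2,3-dihydro-1-benzofuran-7-yl]methyl}-6-ethyl-4-hydroxy-5-methyl-2H-pyran-2-one | C=C(C)[C@H]1Cc2c(O)c(C(=O)C(C)C)c(O)c(Cc3c(O)c(C)c(CC)oc3=O)c2O1 | target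

**Step count**

Total: 17 steps. Longest linear sequence: 12 steps (1–4, 6, 9–14, 17).

**Steps most likely to fail**

Step 9 (key step). The vinylogous-ester stabilisation of 13 may raise the temperature needed for the first ring opening to the point where the siloxyalkyne isomerises to a silylketene or the vinylketene dimerises before it is trapped. Fallback: setting out from 13 and 18, the cyclobutenone is opened photochemically instead of thermally (254 nm, quartz, benzene, rt), so that vinylketene 19 is generated and trapped at room temperature as vinylcyclobutenone 20. Compound 20 is then isolated and heated on its own in toluene (80–110 °C), where only the second ring opening and the 6π-closure remain. The route is rejoined at 23; this fallback makes no compound outside the list (F0).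

Step 17. The quinone methide may be intercepted by oxygen nucleophiles (O-alkylation of the pyranone, acetate, self-condensation through phenol oxygen) faster than C3 of the pyranone adds. Fallback: setting out from 30, buffered HF·pyridine (pyridine, THF, 0 °C) should remove only the primary alkyl silyl ether to give 1-[(2R)-4-hydroxy-7-(hydroxymethyl)-2-(prop-1-en-2-yl)-6-(triisopropylsilyloxy)-2,3-dihydro-1-benzofuran-5-yl]-2-methylpropan-1-one F4. MnO2 in CH2Cl2 should oxidise the benzylic alcohol to (2R)-4-hydroxy-5-(2-methylpropanoyl)-2-(prop-1-en-2-yl)-6-(triisopropylsilyloxy)-2,3-dihydro-1-benzofuran-7-carbaldehyde F5. A reductive Knoevenagel alkylation with pyranone 35 (L-proline catalyst, Hantzsch ester, CH2Cl2, rt) forms the bridge by condensation and immediate transfer hydrogenation of the alkylidene adduct, giving 6-ethyl-4-hydroxy-3-{[(2R)-4-hydroxy-5-(2-methylpropanoyl)-2-(prop-1-en-2-yl)-6-(triisopropylsilyloxy)-2,3-dihydro-1-benzofuran-7-yl]methyl}-5-methyl-2H-pyran-2-one F6. Bu4NF/AcOH in THF then removes the aryl silyl ether, and the route is rejoined at 38.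

Step 14. The isopropyl ketone, flanked by the methoxy group and the bulky silyloxy group, may not reach the planar magnesium chelate, so that demethylation is slow and erosion of the benzylic silyl ether competes. Fallback: setting out from bromide 25, bromine–lithium exchange (t-BuLi, Et2O, −78 °C) and quench with DMF should give (2R)-7-({[tert-butyl(dimethyl)silyl]oxy}methyl)-4-methoxy-2-(prop-1-en-2-yl)-6-(triisopropylsilyloxy)-2,3-dihydro-1-benzofuran-5-carbaldehyde F1. MgI2·OEt2 in toluene should demethylate this 2-methoxybenzaldehyde, whose formyl group chelates without strain, to give (2R)-7-({[tert-butyl(dimethyl)silyl]oxy}methyl)-4-hydroxy-2-(prop-1-en-2-yl)-6-(triisopropylsilyloxy)-2,3-dihydro-1-benzofuran-5-carbaldehyde F2. i-PrMgCl (2.2 equiv, THF, −40 °C) should add to the aldehyde of the magnesium phenoxide to give 1-[(2R)-7-({[tert-butyl(dimethyl)silyl]oxy}methyl)-4-hydroxy-2-(prop-1-en-2-yl)-6-(triisopropylsilyloxy)-2,3-dihydro-1-benzofuran-5-yl]-2-methylpropan-1-ol F3 (epimers at the carbinol carbon). MnO2 in CH2Cl2 then oxidises the benzylic alcohol, and the route is rejoined at 30.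

Further compounds
F0 | step 9 | none | none
F1 | step 14 | (2R)-7-({[tert-butyl(dimethyl)silyl]oxy}methyl)-4-methoxy-2-(prop-1-en-2-yl)-6-(triisopropylsilyloxy)-2,3-dihydro-1-benzofuran-5-carbaldehyde | C=C(C)[C@H]1Cc2c(OC)c(C=O)c(O[Si](C(C)C)(C(C)C)C(C)C)c(CO[Si](C)(C)C(C)(C)C)c2O1
F2 | step 14 | (2R)-7-({[tert-butyl(dimethyl)silyl]oxy}methyl)-4-hydroxy-2-(prop-1-en-2-yl)-6-(triisopropylsilyloxy)-2,3-dihydro-1-benzofuran-5-carbaldehyde | C=C(C)[C@H]1Cc2c(O)c(C=O)c(O[Si](C(C)C)(C(C)C)C(C)C)c(CO[Si](C)(C)C(C)(C)C)c2O1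
F3 | step 14 | 1-[(2R)-7-({[tert-butyl(dimethyl)silyl]oxy}methyl)-4-hydroxy-2-(prop-1-en-2-yl)-6-(triisopropylsilyloxy)-2,3-dihydro-1-benzofuran-5-yl]-2-methylpropan-1-ol | C=C(C)[C@H]1Cc2c(O)c(C(O)C(C)C)c(O[Si](C(C)C)(C(C)C)C(C)C)c(CO[Si](C)(C)C(C)(C)C)c2O1
F4 | step 17 | 1-[(2R)-4-hydroxy-7-(hydroxymethyl)-2-(prop-1-en-2-yl)-6-(triisopropylsilyloxy)-2,3-dihydro-1-benzofuran-5-yl]-2-methylpropan-1-one | C=C(C)[C@H]1Cc2c(O)c(C(=O)C(C)C)c(O[Si](C(C)C)(C(C)C)C(C)C)c(CO)c2O1
F5 | step 17 | (2R)-4-hydroxy-5-(2-methylpropanoyl)-2-(prop-1-en-2-yl)-6-(triisopropylsilyloxy)-2,3-dihydro-1-benzofuran-7-carbaldehyde | C=C(C)[C@H]1Cc2c(O)c(C(=O)C(C)C)c(O[Si](C(C)C)(C(C)C)C(C)C)c(C=O)c2O1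
F6 | step 17 | 6-ethyl-4-hydroxy-3-{[(2R)-4-hydroxy-5-(2-methylpropanoyl)-2-(prop-1-en-2-yl)-6-(triisopropylsilyloxy)-2,3-dihydro-1-benzofuran-7-yl]methyl}-5-methyl-2H-pyran-2-one | C=C(C)[C@H]1Cc2c(O)c(C(=O)C(C)C)c(O[Si](C(C)C)(C(C)C)C(C)C)c(Cc3c(O)c(C)c(CC)oc3=O)c2O1
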